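**Retrosynthetic overview**
1. Only the cyclopentenone ring C1–C5 has to be built. C1 is the quaternary C(OMe)CO2Me carbon (ester carbon C9), C2(OMe)=C3(OMe) is the enol-ether alkene, C4 is the ketone, and C5 carries the enolised cinnamoyl carbon C6; this numbering is used for all intermediates. The C1–C2 bond faces the C4 carbonyl across the ring, so cutting it unfolds the target into an isomeric open-chain cross-conjugated dienone, C2=C3–C4(=O)–C5=C1.
2. Key disconnection C1–C2: an enantioselective Nazarov 4π closure of methyl (2Z,5Z)-3-cinnamoyl-2,5,6-trimethoxy-4-oxohexa-2,5-dienoate on a chiral divalent copper chelate of the C4/C6 dicarbonyl unit. Loss of the C2 proton then gives the target with no later step.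
3. Dienone: the C1–OMe group comes from O-methylation of the enolised triacylmethane, the C5–C1 bond from C-acylation of a 1,3-diketone with methyl chlorooxoacetate, and the C4–C5 bond from acylation of the benzalacetone enolate with (Z)-2,3-dimethoxyacryloyl chloride.
4. Acid chloride: from methyl methoxyacetate by formylation with methyl formate, O-methylation, saponification and chlorination.
5. Ring order: the phenyl ring is bought with benzalacetone, and the cyclopentenone ring is the only ring formed, in the last step.

Key step: step 7

Assumption: the sense of induction is set by the quadrants that the ligand blocks in the square-planar chelate; both ligand antipodes are equally available, and the one that furnishes 1S is used.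

Step 1
Reactants: 1 methyl methoxyacetate; 2 methyl formate
Product: 4 methyl (Z)-2,3-dimethoxyacrylate, via sodium enolate 3 (not isolated)
Conditions: NaH, HCO2Me (excess), THF, 0 °C to rt; then Me2SO4, DMF, 0 °C to rt
Reagents that add atoms: dimethyl sulfate, COS(=O)(=O)OC; sodium hydride, [Na+].[H-] (sodium of 3 only)
Why: Crossed Claisen condensation (formylation) of the only enolisable ester with non-enolisable methyl formate is pulled forward by the stabilised enolate 3, and O-methylation of this hard oxygen nucleophile with dimethyl sulfate in a dipolar aprotic medium, as in beta-methoxyacrylate synthesis, should give the enol ether with the new methoxy group trans to the ester, which is the Z isomer by the priority rules.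

Step 2
Reactants: 4 methyl (Z)-2,3-dimethoxyacrylate
Product: 5 (Z)-2,3-dimethoxyacrylic acid
Conditions: LiOH, THF/H2O, 0 °C to rt; then 1 M HCl to pH 3, 0 °C
Reagents that add atoms: lithium hydroxide, [Li+].[OH-]
Why: Ester saponification by acyl-oxygen cleavage is a step that 3-alkoxyacrylates are known to tolerate because the vinylogous carbonate is a poor acceptor for hydroxide, and the brief cold acidification leaves the enol ether and its geometry untouched.

Step 3
Reactants: 5 (Z)-2,3-dimethoxyacrylic acid
Product: 6 (Z)-2,3-dimethoxyacryloyl chloride
Conditions: (COCl)2, DMF (cat.), CH2Cl2, 0 °C to rt; evaporate, use crude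
Reagents that add atoms: oxalyl chloride, ClC(=O)C(=O)Cl
Why: Acid chloride formation through the Vilsmeier-type chloroiminium salt, routine for 3-alkoxyacrylic acids, provides an acyl donor hard enough to be taken at the carbonyl carbon, whereas ester 4 would be attacked by an enolate at its beta carbon with loss of methoxide.

Step 4
Reactants: 7 benzalacetone ((E)-4-phenylbut-3-en-2-one); 6 (Z)-2,3-dimethoxyacryloyl chloride
Product: 9 (1E,6Z)-6,7-dimethoxy-1-phenylhepta-1,6-diene-3,5-dione (largely enolised), via lithium enolate 8 (not isolated)
Conditions: 7 (2.1 equiv), LiN(SiMe3)2 (2.1 equiv), THF, -78 °C; then 6 (1 equiv), -78 °C; AcOH, -78 °C; pH 7 buffer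
Reagents that add atoms: lithium hexamethyldisilazide, [Li]N([Si](C)(C)C)[Si](C)(C)C (lithium of 8 only)
Why: C-acylation of a preformed kinetic lithium enolate with an acid chloride (Claisen-type 1,3-diketone synthesis) works at -78 °C because the second equivalent of 8 removes the acidic C5 proton of the product and stores it as its lithium diketonate, and the cold acetic acid quench and neutral work-up avoid the acid-induced loss of methanol that would turn this 5-methoxypent-4-ene-1,3-dione into a 4-pyranone.

Step 5
Reactants: 9 (1E,6Z)-6,7-dimethoxy-1-phenylhepta-1,6-diene-3,5-dione; 10 methyl chlorooxoacetate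
Product: 11 methyl (5Z)-3-[(E)-cinnamoyl]-2-hydroxy-5,6-dimethoxy-4-oxohexa-2,5-dienoate (enol form of the triacylmethane)
Conditions: MgCl2, pyridine, CH2Cl2, 0 °C; cold 0.5 M HCl wash; use at once
Reagents that add atoms: none
Why: Soft-enolisation C-acylation with MgCl2 and pyridine succeeds because the magnesium chelate occupies both diketonate oxygens, so the very electrophilic acid chloride 10 is taken at carbon C5 and the triacylmethane rests as its magnesium salt until the acid wash.

Step 6
Reactants: 11 methyl (5Z)-3-[(E)-cinnamoyl]-2-hydroxy-5,6-dimethoxy-4-oxohexa-2,5-dienoate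
Product: 12 methyl (2Z,5Z)-3-[(E)-cinnamoyl]-2,5,6-trimethoxy-4-oxohexa-2,5-dienoate
Conditions: Me3SiCHN2 (1.05 equiv), toluene/MeOH 5:1, -10 to 0 °C
Reagents that add atoms: (trimethylsilyl)diazomethane, C[Si](C)(C)C=[N+]=[N-]
Why: O-methylation of a strongly acidic enol by a diazoalkane (proton transfer, then methyl transfer to the oxygen of the ion pair): as in 2,4-dioxo esters the enol hydroxyl of 11 should reside on C1, the carbonyl carbon made most electrophilic by the adjacent ester, so the C1 enol ether is the expected main product, its regioisomers are removed by chromatography on neutral silica, and the geometry at the push-pull C5=C1 bond is of no concern because it equilibrates in step 7.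

Step 7
Reactants: 12 methyl (2Z,5Z)-3-[(E)-cinnamoyl]-2,5,6-trimethoxy-4-oxohexa-2,5-dienoate
Product: 14 methyl (1S,5Z)-5-[(2E)-1-hydroxy-3-phenylprop-2-en-1-ylidene]-1,2,3-trimethoxy-4-oxocyclopent-2-ene-1-carboxylate (CNP0305038.1), via oxyallyl zwitterion 13 (not isolated)
Conditions: [Cu(t-Bu-box)](SbF6)2 (10 mol %, in the antipode that leads to the 1S product), 4 Å MS, CH2Cl2, -20 °C to rt (t-Bu-box = 2,2'-(propane-2,2-diyl)bis[4-tert-butyl-4,5-dihydrooxazole])
Reagents that add atoms: none
Why: The dicationic copper bisoxazoline complex binds the C4 and C6 carbonyl oxygens in a six-membered chelate and so polarises 12 into a copper diketonate (C4–C5–C6) flanked by a cation at C1 that its methoxy group stabilises and its ester destabilises; conrotatory 4π closure of the U-shaped pentadienyl cation C2=C3–C4–C5=C1 joins C1 to C2 and gives 13, whose C3 oxocarbenium ion sheds the only neighbouring proton (C2–H) to set C2=C3, and return of that proton to the diketonate releases enol 14 and the catalyst. The closest known reaction type is the polarised Nazarov cyclisation of 2-alkoxy-4-acyl (or 4-alkoxycarbonyl) divinyl ketones under divalent copper bisoxazoline or Sc(OTf)3-pybox catalysis. The cyclopentenone ring (C1 to C5) is closed by this thermal electrocyclisation, formally a 5-endo-trig attack of the enol-ether carbon C2 on C1. C1 is the only lasting stereocentre (C2 of 13 is flattened again) and is fixed by the sense of conrotation together with the geometry at C5=C1: the tert-butyl groups on the ligand of the required handedness should allow only the twist in which, with C4, C5, C1, C2 and C3 drawn clockwise, the inward C1 methoxy group turns away from the viewer and the ester towards the viewer, which is the 1S configuration. The push-pull C5=C1 bond can rotate in the chelate, but allylic strain favours the 2Z arrangement, in which the small methoxy group faces the substituted C3 arm and the larger ester faces the C7–H of the styryl arm, so that one geometry feeds the closure. The step also needs the dimethoxyvinyl arm to react ahead of the styryl arm of the second dienone (C8=C7–C6(=O)–C5=C1), which the C3 methoxy group secures because only that closure leaves a heteroatom-stabilised cation, while the non-nucleophilic SbF6 counter-ion and the sieves hold back demethylation or hydrolysis on the way to 4-pyranones.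

**Compound list**
1 | methyl methoxyacetate | COCC(=O)OC | starting material
2 | methyl formate | COC=O | starting material
3 | sodium enolate of methyl 2-methoxy-3-oxopropanoate (configurationally labile) | [Na+].[O-]C=C(OC)C(=O)OC | intermediate
4 | methyl (Z)-2,3-dimethoxyacrylate | CO/C=C(\OC)C(=O)OC | intermediate
5 | (Z)-2,3-dimethoxyacrylic acid | CO/C=C(\OC)C(=O)O | intermediate
6 | (Z)-2,3-dimethoxyacryloyl chloride | CO/C=C(\OC)C(=O)Cl | intermediate
7 | benzalacetone, (E)-4-phenylbut-3-en-2-one | CC(=O)/C=C/c1ccccc1 | starting material
8 | lithium (E)-4-phenylbuta-1,3-dien-2-olate | [Li+].C=C([O-])/C=C/c1ccccc1 | intermediate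
9 | (1E,6Z)-6,7-dimethoxy-1-phenylhepta-1,6-diene-3,5-dione (drawn as the diketo form) | CO/C=C(\OC)C(=O)CC(=O)/C=C/c1ccccc1 | intermediate
10 | methyl chlorooxoacetate | COC(=O)C(=O)Cl | starting material
11 | methyl (5Z)-3-[(E)-cinnamoyl]-2-hydroxy-5,6-dimethoxy-4-oxohexa-2,5-dienoate (enol alkene tautomerically labile) | CO/C=C(\OC)C(=O)C(C(=O)/C=C/c1ccccc1)=C(O)C(=O)OC | intermediate
12 | methyl (2Z,5Z)-3-[(E)-cinnamoyl]-2,5,6-trimethoxy-4-oxohexa-2,5-dienoate (Nazarov precursor; C2=C3 of the name is configurationally labile) | CO/C=C(\OC)C(=O)/C(C(=O)/C=C/c1ccccc1)=C(\OC)C(=O)OC | intermediate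
13 | cyclised oxyallyl zwitterion, drawn free of copper; C1 and C2 methoxy groups cis | COC(=O)[C@@]1(OC)[C@H](OC)C(=[O+]C)C([O-])=C1C(=O)/C=C/c1ccccc1 | intermediate
14 | methyl (1S,5Z)-5-[(2E)-1-hydroxy-3-phenylprop-2-en-1-ylidene]-1,2,3-trimethoxy-4-oxocyclopent-2-ene-1-carboxylate, CNP0305038.1 | COC(=O)[C@@]1(OC)C(OC)=C(OC)C(=O)/C1=C(O)/C=C/c1ccccc1 | target

**Step count and risks**

Total step count: 7. Longest linear sequence: 7 steps (1 to 14 through 4, 5, 6, 9, 11 and 12).

Steps most likely to fail:

1. Step 7.
   - The electrocyclisation may stall, because methoxy donors on both termini stabilise the open cation.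
   - Enantiocontrol may be lost through rotation about the push-pull C5=C1 bond or through a proton-catalysed background closure.
   - Fallback, from 12 back to 14: catalyst control is given up. Compound 12 is closed with a stoichiometric achiral promoter (Sc(OTf)3, CH2Cl2/(CF3)2CHOH, rt) to racemic methyl (5Z)-5-[(2E)-1-hydroxy-3-phenylprop-2-en-1-ylidene]-1,2,3-trimethoxy-4-oxocyclopent-2-ene-1-carboxylate F1. The enantiomers are then separated by preparative chromatography on an amylose tris(3,5-dimethylphenylcarbamate) phase, and the 1S enantiomer is 14.

2. Step 6.
   - The methyl group may be transferred to the enol oxygen on C4 or C6 instead of C1.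
   - The acidic triacylmethane may lose methanol with ring closure through oxygen.
   - Methanol may strip off the oxalyl group by retro-Claisen cleavage.
   - Fallback, from 9 back to 12, bypassing 11: the magnesium chelate of 9 (MgCl2, Et3N, CH2Cl2, 0 °C) is condensed with commercial methyl 2,2-dichloro-2-methoxyacetate (COC(Cl)(Cl)C(=O)OC), which delivers C1 with its methoxy group already in place. Attack through C5 would give methyl (5Z)-2-chloro-3-[(E)-cinnamoyl]-2,5,6-trimethoxy-4-oxohex-5-enoate F2. This loses hydrogen chloride by an E1cB path to give 12, so no choice among three enol oxygens arises.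

3. Step 4.
   - The enolate may undergo O-acylation.
   - The enolate may attack the beta carbon of the acid chloride.
   - The diketone may lose methanol under acid during work-up.
   - Fallback, from 7 back to 11, bypassing 9: the order of assembly is reversed. Claisen condensation of 7 with dimethyl oxalate (NaOMe, MeOH, rt) gives methyl (2Z,5E)-2-hydroxy-4-oxo-6-phenylhexa-2,5-dienoate F3. Its magnesium chelate (MgCl2, pyridine, CH2Cl2, 0 °C) is then C-acylated at C5 with acid chloride 6 to give 11.

**Further compounds**
F1 | step 7 | racemic methyl (5Z)-5-[(2E)-1-hydroxy-3-phenylprop-2-en-1-ylidene]-1,2,3-trimethoxy-4-oxocyclopent-2-ene-1-carboxylate | COC(=O)C1(OC)C(OC)=C(OC)C(=O)/C1=C(O)/C=C/c1ccccc1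
F2 | step 6 | methyl (5Z)-2-chloro-3-[(E)-cinnamoyl]-2,5,6-trimethoxy-4-oxohex-5-enoate | CO/C=C(\OC)C(=O)C(C(=O)/C=C/c1ccccc1)C(Cl)(OC)C(=O)OC
F3 | step 4 | methyl (2Z,5E)-2-hydroxy-4-oxo-6-phenylhexa-2,5-dienoate | COC(=O)/C(O)=C/C(=O)/C=C/c1ccccc1
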